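## Retrosynthetic overview

1. Target 18 comes from its tetra-O-benzyl ether 17 by global hydrogenolysis; no ring is formed in that step.
2. Ring A of the naphthalene (C1 aryl, C2 benzyl, C3 OH, C4 H, fused to ring B at C4a/C8a) is the last ring made: 17 arises from isocoumarin 11 and aryl Grignard reagent 14, the aryl–C1 bond forming by addition to the lactone carbonyl and the C1–C2 bond by the aldol closure that follows in the same flask.
3. Enabling feature: in ring A the aryl-bearing C1 and the hydroxyl-bearing C3 are 1,3-related, with the benzyl-bearing C2 between them and an unsubstituted C4 next to ring B. Ring A is therefore the aldol-condensation form of a 1,5-diketone (C1=O, C3=O), and the enol lactone of that diketone is a 3-(2-arylethyl)isocoumarin with C1 at the carboxyl level.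
4. Isocoumarin 11 comes from 2-alkynylbenzoic acid 10 (6-endo-dig lactonization), itself from Sonogashira coupling of iodosyringate 3 with homopropargyl arene 8.
5. Order of ring formation: the three benzene rings are bought (methyl syringate, a benzyl chloride, a bromophenol); the pyranone ring is closed in step 7; carbocyclic ring A replaces it in step 9.

Key step: step 9

Remark: the target has no stereocentre, and the aryl–naphthyl axis carries no descriptor, so no atroposelectivity is sought (racemate expected if rotation is slow).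

## Route

Step 1
Reactants: 1 methyl 4-hydroxy-3,5-dimethoxybenzoate (methyl syringate)
Product: 2 methyl 4-(benzyloxy)-3,5-dimethoxybenzoate
Conditions: BnBr, K2CO3, DMF, 60 °C
Reagents that add atoms: benzyl bromide, BrCc1ccccc1
Why: Williamson ether synthesis; the phenoxide para to the ester is alkylated by the benzylic bromide (SN2), and no other nucleophilic site is present.

Step 2
Reactants: 2 methyl 4-(benzyloxy)-3,5-dimethoxybenzoate
Product: 3 methyl 4-(benzyloxy)-2-iodo-3,5-dimethoxybenzoate
Conditions: I2, CF3CO2Ag, CHCl3, rt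
Reagents that add atoms: iodine, II
Why: Electrophilic aromatic iodination at one of the two equivalent free positions of the trialkoxy ring (ortho and para to methoxy groups), which is far more activated than the phenyl ring of the benzyl ether.

Step 3
Reactants: 4 trimethyl(prop-1-yn-1-yl)silane; 5 3,4-bis(benzyloxy)benzyl chloride
Product: 7 [4-[3,4-bis(benzyloxy)phenyl]but-1-yn-1-yl]trimethylsilane, via 3-(trimethylsilyl)prop-2-ynyllithium 6 (not isolated)
Conditions: 4, n-BuLi, THF, −78 °C; then 5, −78 °C to rt
Reagents that add atoms: none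
Why: Propargylic lithiation of the silylpropyne followed by SN2 alkylation with the reactive benzylic chloride; the silyl group blocks the alkyne terminus and steers alkylation to the propargylic carbon, so the homopropargyl arene should form without allene.

Step 4
Reactants: 7 [4-[3,4-bis(benzyloxy)phenyl]but-1-yn-1-yl]trimethylsilane
Product: 8 1,2-bis(benzyloxy)-4-(but-3-yn-1-yl)benzene
Conditions: K2CO3 (cat.), MeOH/THF, rt
Reagents that add atoms: none
Why: Base-catalysed protodesilylation of an alkynylsilane (methoxide attack at silicon); benzyl ethers are inert.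

Step 5
Reactants: 3 methyl 4-(benzyloxy)-2-iodo-3,5-dimethoxybenzoate; 8 1,2-bis(benzyloxy)-4-(but-3-yn-1-yl)benzene
Product: 9 methyl 4-(benzyloxy)-2-[4-[3,4-bis(benzyloxy)phenyl]but-1-yn-1-yl]-3,5-dimethoxybenzoate
Conditions: Pd(PPh3)2Cl2 (5 mol%), CuI (10 mol%), Et3N, DMF, 60 °C
Reagents that add atoms: none
Why: Sonogashira coupling; the iodide was chosen so that zerovalent palladium inserts readily despite the two ortho substituents and the electron-rich ring, and the ester and benzyl ethers are spectators.

Step 6
Reactants: 9 methyl 4-(benzyloxy)-2-[4-[3,4-bis(benzyloxy)phenyl]but-1-yn-1-yl]-3,5-dimethoxybenzoate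
Product: 10 4-(benzyloxy)-2-[4-[3,4-bis(benzyloxy)phenyl]but-1-yn-1-yl]-3,5-dimethoxybenzoic acid
Conditions: LiOH, THF/MeOH/H2O, 50 °C; then 1 M HCl to pH 3
Reagents that add atoms: lithium hydroxide, [Li+].[OH-]
Why: Saponification of the methyl ester; the aqueous hydroxide is too weak a base to isomerize the alkyne or to cleave benzyl ethers.

Step 7
Reactants: 10 4-(benzyloxy)-2-[4-[3,4-bis(benzyloxy)phenyl]but-1-yn-1-yl]-3,5-dimethoxybenzoic acid
Product: 11 6-(benzyloxy)-3-[2-[3,4-bis(benzyloxy)phenyl]ethyl]-5,7-dimethoxy-1H-isochromen-1-one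
Conditions: Ph3PAuCl (5 mol%), AgOTf (5 mol%), CH2Cl2, rt
Reagents that add atoms: none
Why: Gold-catalysed 6-endo-dig cycloisomerization; cationic monovalent gold activates the alkyne, the carboxyl oxygen attacks the distal alkyne carbon anti to gold and protodeauration gives the isocoumarin, the mode known for ortho-alkynylbenzoic acids and esters carrying alkyl-substituted alkynes.

Step 8
Reactants: 12 4-bromo-3-methoxyphenol
Product: 13 4-(benzyloxy)-1-bromo-2-methoxybenzene
Conditions: BnBr, K2CO3, acetone, reflux
Reagents that add atoms: benzyl bromide, BrCc1ccccc1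
Why: Williamson ether synthesis on the only phenol; the aryl bromide is untouched.

Step 9
Reactants: 11 6-(benzyloxy)-3-[2-[3,4-bis(benzyloxy)phenyl]ethyl]-5,7-dimethoxy-1H-isochromen-1-one; 13 4-(benzyloxy)-1-bromo-2-methoxybenzene
Product: 17 7-(benzyloxy)-4-[4-(benzyloxy)-2-methoxyphenyl]-3-[3,4-bis(benzyloxy)benzyl]-6,8-dimethoxynaphthalen-2-ol, via arylmagnesium bromide 14 (not isolated), via ring-opened 1,5-diketone 15 (not isolated), via cyclic aldol adduct 16 (not isolated)
Conditions: 13, Mg, THF, 50 °C; then 11 (1.1 equiv of 14), THF, 0 °C to rt; then KOH, MeOH, 65 °C, under N2; aq. HCl work-up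
Reagents that add atoms: none
Why: Grignard reagent 14 adds to the lactone carbonyl of 11 (the new aryl–C1 bond), the hemiketal salt opens by loss of the enolate, protic equilibration in KOH/MeOH gives 1,5-diketone 15, its side-chain enolate (the future C2) attacks the diaryl ketone to give aldol adduct 16, and E1cB loss of water followed by enolization should deliver naphthol 17. The closest known reaction types are the Fujimoto–Belleau reaction of enol lactones with Grignard reagents (here with the aldol polarity reversed, because the aryl group has no α-hydrogen), the addition of aryl Grignard reagents to isocoumarins used to prepare 1-aryl-2-benzopyrylium salts, and the alkali-induced ring opening and reclosure of 3-alkyl-2-benzopyrylium pseudobases to 2-naphthols. Ring A closes by a 6-(enolendo)-exo-trig aldol addition and is then aromatized by dehydration. No stereocentre survives, since C1 and C2 of 16 are formed without control and both become sp2 carbons. The step needs mono-addition and closure through carbon instead of oxygen: one equivalent of 14 at 0 °C meets a lactone that is more electrophilic than the ortho-substituted, doubly alkoxy-donated diaryl ketone released from it, the competing benzylic enolate at C4 could only close a four-membered ring, and oxygen closure to the pseudobase is reversible in base, so the material should drain into the aromatic naphtholate.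

Step 10
Reactants: 17 7-(benzyloxy)-4-[4-(benzyloxy)-2-methoxyphenyl]-3-[3,4-bis(benzyloxy)benzyl]-6,8-dimethoxynaphthalen-2-ol
Product: 18 3-(3,4-dihydroxybenzyl)-4-(4-hydroxy-2-methoxyphenyl)-6,8-dimethoxynaphthalene-2,7-diol
Conditions: H2 (1 atm), 10% Pd/C, EtOAc/MeOH, rt, degassed work-up
Reagents that add atoms: none
Why: Hydrogenolysis of the four aryl benzyl ethers; methyl ethers, the diarylmethane carbon and the naphthalene core are not reduced under these mild conditions.

## Compound list

1 | methyl 4-hydroxy-3,5-dimethoxybenzoate (methyl syringate) | COC(=O)c1cc(OC)c(O)c(OC)c1 | starting material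
2 | methyl 4-(benzyloxy)-3,5-dimethoxybenzoate | COC(=O)c1cc(OC)c(OCc2ccccc2)c(OC)c1 | intermediate
3 | methyl 4-(benzyloxy)-2-iodo-3,5-dimethoxybenzoate | COC(=O)c1cc(OC)c(OCc2ccccc2)c(OC)c1I | intermediate
4 | trimethyl(prop-1-yn-1-yl)silane | CC#C[Si](C)(C)C | starting material
5 | 3,4-bis(benzyloxy)benzyl chloride | ClCc1ccc(OCc2ccccc2)c(OCc2ccccc2)c1 | starting material
6 | [3-(trimethylsilyl)prop-2-yn-1-yl]lithium | [Li]CC#C[Si](C)(C)C | intermediate (not isolated)
7 | [4-[3,4-bis(benzyloxy)phenyl]but-1-yn-1-yl]trimethylsilane | C[Si](C)(C)C#CCCc1ccc(OCc2ccccc2)c(OCc2ccccc2)c1 | intermediate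
8 | 1,2-bis(benzyloxy)-4-(but-3-yn-1-yl)benzene | C#CCCc1ccc(OCc2ccccc2)c(OCc2ccccc2)c1 | intermediate
9 | methyl 4-(benzyloxy)-2-[4-[3,4-bis(benzyloxy)phenyl]but-1-yn-1-yl]-3,5-dimethoxybenzoate | COC(=O)c1cc(OC)c(OCc2ccccc2)c(OC)c1C#CCCc1ccc(OCc2ccccc2)c(OCc2ccccc2)c1 | intermediate
10 | 4-(benzyloxy)-2-[4-[3,4-bis(benzyloxy)phenyl]but-1-yn-1-yl]-3,5-dimethoxybenzoic acid | OC(=O)c1cc(OC)c(OCc2ccccc2)c(OC)c1C#CCCc1ccc(OCc2ccccc2)c(OCc2ccccc2)c1 | intermediate
11 | 6-(benzyloxy)-3-[2-[3,4-bis(benzyloxy)phenyl]ethyl]-5,7-dimethoxy-1H-isochromen-1-one | O=C1OC(CCc2ccc(OCc3ccccc3)c(OCc3ccccc3)c2)=Cc2c(OC)c(OCc3ccccc3)c(OC)cc12 | intermediate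
12 | 4-bromo-3-methoxyphenol | COc1cc(O)ccc1Br | starting material
13 | 4-(benzyloxy)-1-bromo-2-methoxybenzene | COc1cc(OCc2ccccc2)ccc1Br | intermediate
14 | [4-(benzyloxy)-2-methoxyphenyl]magnesium bromide | COc1cc(OCc2ccccc2)ccc1[Mg]Br | intermediate (not isolated)
15 | 1-[3-(benzyloxy)-6-[4-(benzyloxy)-2-methoxybenzoyl]-2,4-dimethoxyphenyl]-4-[3,4-bis(benzyloxy)phenyl]butan-2-one | COc1cc(OCc2ccccc2)ccc1C(=O)c1cc(OC)c(OCc2ccccc2)c(OC)c1CC(=O)CCc1ccc(OCc2ccccc2)c(OCc2ccccc2)c1 | intermediate (not isolated)
16 | 7-(benzyloxy)-4-[4-(benzyloxy)-2-methoxyphenyl]-3-[3,4-bis(benzyloxy)benzyl]-4-hydroxy-6,8-dimethoxy-3,4-dihydronaphthalen-2(1H)-one (configuration at C3 and C4 uncontrolled, transient) | COc1cc(OCc2ccccc2)ccc1C1(O)C(Cc2ccc(OCc3ccccc3)c(OCc3ccccc3)c2)C(=O)Cc2c(OC)c(OCc3ccccc3)c(OC)cc12 | intermediate (not isolated)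
17 | 7-(benzyloxy)-4-[4-(benzyloxy)-2-methoxyphenyl]-3-[3,4-bis(benzyloxy)benzyl]-6,8-dimethoxynaphthalen-2-ol | COc1cc(OCc2ccccc2)ccc1-c1c(Cc2ccc(OCc3ccccc3)c(OCc3ccccc3)c2)c(O)cc2c(OC)c(OCc3ccccc3)c(OC)cc12 | intermediate
18 | 3-(3,4-dihydroxybenzyl)-4-(4-hydroxy-2-methoxyphenyl)-6,8-dimethoxynaphthalene-2,7-diol | COc1cc(O)ccc1-c1c(Cc2ccc(O)c(O)c2)c(O)cc2c(OC)c(O)c(OC)cc12 | target

## Step count and risks

Total steps: 10. Longest linear sequence: 7 steps (1, 2, 5, 6, 7, 9, 10; the branch 3, 4, 5, 6, 7, 9, 10 is equally long).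

Steps most likely to fail:

1. Step 9 (key step). What may go wrong: a second addition of the Grignard reagent to the diaryl ketone released on ring opening, or stalling at the open-chain or pseudobase stage because the electron-rich, hindered ketone is attacked too slowly by the enolate. The fallback sets out from acid 10 and excludes over-addition. Amide coupling (EDC·HCl, HOBt, MeNHOMe·HCl, iPr2NEt, CH2Cl2) should give the Weinreb amide 4-(benzyloxy)-2-[4-[3,4-bis(benzyloxy)phenyl]but-1-yn-1-yl]-N,3,5-trimethoxy-N-methylbenzamide F1. Grignard reagent 14 (made from 13 as in step 9) then adds once, through the stable chelated tetrahedral intermediate, to give [4-(benzyloxy)-2-[4-[3,4-bis(benzyloxy)phenyl]but-1-yn-1-yl]-3,5-dimethoxyphenyl][4-(benzyloxy)-2-methoxyphenyl]methanone F2. Ketone-assisted hydration of the alkyne (Ph3PAuNTf2 cat., wet 1,4-dioxane, 60 °C) should give diketone 15, where the fallback comes back to the route; 15 is closed to 17 with KOH/MeOH as in the second stage of step 9.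

2. Step 7. What may go wrong: attack of the carboxyl oxygen on the proximal alkyne carbon (5-exo-dig), which the ortho- and para-methoxy groups of ring B favour electronically, or gold-promoted hydroarylation of the alkyne by the dialkoxyphenyl ring. The fallback sets out from iodide 3 and chloride 5 and fixes the regiochemistry by C–C bond formation (ortho-toluate anion chemistry). Suzuki–Miyaura methylation of 3 (trimethylboroxine, Pd(dppf)Cl2, K2CO3, 1,4-dioxane, 100 °C) should give methyl 4-(benzyloxy)-3,5-dimethoxy-2-methylbenzoate F3. Alkylation of ethyl acetate with 5 (LDA, THF/DMPU, −78 °C) should give ethyl 3-[3,4-bis(benzyloxy)phenyl]propanoate F4. Lateral deprotonation of F3 (LDA, THF, −78 °C) and Claisen-type acylation by F4 should give the keto ester methyl 4-(benzyloxy)-2-[4-[3,4-bis(benzyloxy)phenyl]-2-oxobutyl]-3,5-dimethoxybenzoate F5. Acid-catalysed enol lactonization (p-TsOH, toluene, reflux) returns to the route at isocoumarin 11.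

3. Step 10. What may go wrong: incomplete cleavage of the four benzyl ethers or, on long exposure, partial ring saturation and air oxidation of the very electron-rich polyphenol. The fallback sets out from 17 and uses Lewis-acid debenzylation with BCl3 and pentamethylbenzene as cation scavenger (CH2Cl2, −78 °C), conditions that leave aryl methyl ethers intact; it arrives directly at target 18 and makes no new compound (entry F0).

## Further compounds

F1 | step 9 | 4-(benzyloxy)-2-[4-[3,4-bis(benzyloxy)phenyl]but-1-yn-1-yl]-N,3,5-trimethoxy-N-methylbenzamide | CON(C)C(=O)c1cc(OC)c(OCc2ccccc2)c(OC)c1C#CCCc1ccc(OCc2ccccc2)c(OCc2ccccc2)c1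
F2 | step 9 | [4-(benzyloxy)-2-[4-[3,4-bis(benzyloxy)phenyl]but-1-yn-1-yl]-3,5-dimethoxyphenyl][4-(benzyloxy)-2-methoxyphenyl]methanone | COc1cc(OCc2ccccc2)ccc1C(=O)c1cc(OC)c(OCc2ccccc2)c(OC)c1C#CCCc1ccc(OCc2ccccc2)c(OCc2ccccc2)c1
F3 | step 7 | methyl 4-(benzyloxy)-3,5-dimethoxy-2-methylbenzoate | COC(=O)c1cc(OC)c(OCc2ccccc2)c(OC)c1C
F4 | step 7 | ethyl 3-[3,4-bis(benzyloxy)phenyl]propanoate | CCOC(=O)CCc1ccc(OCc2ccccc2)c(OCc2ccccc2)c1
F5 | step 7 | methyl 4-(benzyloxy)-2-[4-[3,4-bis(benzyloxy)phenyl]-2-oxobutyl]-3,5-dimethoxybenzoate | COC(=O)c1cc(OC)c(OCc2ccccc2)c(OC)c1CC(=O)CCc1ccc(OCc2ccccc2)c(OCc2ccccc2)c1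
F0 | step 10 | none | none
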